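**Retrosynthetic overview**

1. Target 16 comes from heptamethyl ether 15 by global O-demethylation; 15 comes from phenol 13 and iodoarene 14 by an Ullmann ether synthesis that attaches the 3,5-dioxygenated phenoxy ring (ring A) to the only free OH.
2. The dibenzo-1,4-dioxin ring of 13 is not closed directly: oxidative dearomatisation of bis-phenol 11 gives a spiro 1,3-dioxole ketal (a five-membered O–C–O ring on a cyclohexa-2,4-dienone), which expands to the six-membered dioxin by a 1,2-oxygen shift.
3. Enabling feature: in 11 the outer phenol ring (ring B) has C1–OH (para to an OMe), C2 carrying the diaryl-ether oxygen and C3–H. The dibenzofuran ring (ring C) has its 1-OH ortho to that ether oxygen, so ipso attack at C2 gives the ketal and C3–H is the terminus of the shift.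
4. 11 comes from 7 and 8: SNAr of a salicylaldehyde-type dibenzofuranol on an ortho-fluorobenzaldehyde, then a double Baeyer–Villiger/Dakin oxidation turns both CHO groups into the two OH groups.
5. 7 comes from 1 and 3. Order of ring formation: furan (Chan–Lam ether, Pd direct arylation), then the transient 1,3-dioxole, then the 1,4-dioxin; ring A is attached last.

Key step: step 8

Remark: the target is planar and has no stereogenic element, so no stereocontrol is needed; compounds 1, 3, 8 and 14 are taken as commercially available.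

**Step 1**
Reactants: 1 4-(benzyloxy)-3-methoxyphenol
Product: 2 4-(benzyloxy)-2-bromo-5-methoxyphenol
Conditions: NBS (1.0 equiv), MeCN, −20 → 0 °C
Reagents that add atoms: N-bromosuccinimide, O=C1CCC(=O)N1Br
Why: Electrophilic aromatic bromination should go to C6 of 1, which is ortho to the free OH, para to the OMe and less hindered than C2 between OH and OMe.

**Step 2**
Reactants: 2 4-(benzyloxy)-2-bromo-5-methoxyphenol; 3 (3,5-dimethoxyphenyl)boronic acid
Product: 4 1-(benzyloxy)-5-bromo-4-(3,5-dimethoxyphenoxy)-2-methoxybenzene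
Conditions: Cu(OAc)2 (20 mol%), pyridine, 4 Å MS, CH2Cl2, O2 (1 atm), rt
Reagents that add atoms: none
Why: The Chan–Lam–Evans oxidative O-arylation of a phenol with an arylboronic acid leaves the ortho C–Br bond untouched, which a classical Ullmann coupling would not.

**Step 3**
Reactants: 4 1-(benzyloxy)-5-bromo-4-(3,5-dimethoxyphenoxy)-2-methoxybenzene
Product: 5 2-(benzyloxy)-3,7,9-trimethoxydibenzo[b,d]furan
Conditions: Pd(OAc)2 (5 mol%), PCy3·HBF4 (10 mol%), K2CO3, DMA, 130 °C
Reagents that add atoms: none
Why: Pd-catalysed intramolecular direct C–H arylation (concerted metalation–deprotonation) of a 2-bromodiaryl ether closes the furan ring, and the two ortho C–H positions of the 3,5-dimethoxyphenoxy ring are equivalent, so only one dibenzofuran can form.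

**Step 4**
Reactants: 5 2-(benzyloxy)-3,7,9-trimethoxydibenzo[b,d]furan
Product: 6 3,7,9-trimethoxydibenzo[b,d]furan-2-ol
Conditions: H2 (1 atm), 10% Pd/C, EtOAc/MeOH, rt
Reagents that add atoms: none
Why: Hydrogenolysis cleaves the benzyl ether only; aryl methyl ethers and the dibenzofuran are inert.

**Step 5**
Reactants: 6 3,7,9-trimethoxydibenzo[b,d]furan-2-ol
Product: 7 2-hydroxy-3,7,9-trimethoxydibenzo[b,d]furan-1-carbaldehyde
Conditions: MgCl2, Et3N, (CH2O)n, MeCN, reflux
Reagents that add atoms: paraformaldehyde (as formaldehyde), C=O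
Why: The Casnati–Skattebøl ortho-formylation delivers formaldehyde through the magnesium phenoxide only to a position ortho to the OH, and C1 is the only free one because C3 carries OMe.

**Step 6**
Reactants: 7 2-hydroxy-3,7,9-trimethoxydibenzo[b,d]furan-1-carbaldehyde; 8 2-fluoro-4,6-dimethoxybenzaldehyde
Product: 9 2-(2-formyl-3,5-dimethoxyphenoxy)-3,7,9-trimethoxydibenzo[b,d]furan-1-carbaldehyde
Conditions: K2CO3, DMF, 110 °C, N2
Reagents that add atoms: none
Why: SNAr should work because the ortho-formyl group activates the C–F bond of 8 while both OMe groups are meta to fluorine and do not deactivate it.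

**Step 7**
Reactants: 9 2-(2-formyl-3,5-dimethoxyphenoxy)-3,7,9-trimethoxydibenzo[b,d]furan-1-carbaldehyde
Product: 11 2-(2-hydroxy-3,5-dimethoxyphenoxy)-3,7,9-trimethoxydibenzo[b,d]furan-1-ol, via bis-formate 10 (not isolated)
Conditions: mCPBA (2.6 equiv), CH2Cl2, 0 °C → rt; then K2CO3 (cat.), MeOH, rt, Ar
Reagents that add atoms: meta-chloroperbenzoic acid, OOC(=O)c1cccc(Cl)c1
Why: In this Baeyer–Villiger (Dakin-type) oxidation both formyl groups sit on electron-rich rings, ortho to an aryloxy oxygen and between two ortho substituents, which favours aryl over hydride migration to aryl formates that methanol then cleaves.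

**Step 8**
Reactants: 11 2-(2-hydroxy-3,5-dimethoxyphenoxy)-3,7,9-trimethoxydibenzo[b,d]furan-1-ol
Product: 13 hexa-O-methyl benzofuro-fused dibenzo[b,e][1,4]dioxin phenol (free OH on ring B between its OMe carbon and the dioxin carbon), via spiroketal dienone 12 (not isolated)
Conditions: PhI(OAc)2 (1.0 equiv), CH2Cl2/HFIP 4:1, 0.01 M, −40 °C; then BF3·OEt2 (30 mol%), −40 → 0 °C
Reagents that add atoms: none
Why: Proposed new method: PhI(OAc)2 should oxidise the 2-aryloxy-4,6-dimethoxyphenol ring (the easier ring to oxidise because of its para-OMe) to a phenoxenium ion, which the dibenzofuran 1-OH traps at the ipso carbon C2 that already carries the ether oxygen (5-exo-trig) to give the spiro 1,3-dioxole ketal 12; this part follows the known iodine(III) dearomatising spiroketalisation of phenols to quinone monoketals. BF3 then activates the dienone C=O, which puts cationic character on C3–H next to the spiro carbon, and one ketal oxygen moves from C2 to C3 through an oxiranium-like three-membered transition state before loss of H+ rearomatises, so the five-membered O–C–O ring grows by one carbon into the 1,4-dioxin; the closest known reactions are the dienone–phenol rearrangement with 1,2-acyloxy shift of quinol acetates and the ring expansion of 2-(1-haloalkyl)-1,3-dioxolanes to 1,4-dioxenes. No stereocentre results, since the spiro carbon of 12 becomes aromatic again. The step needs the right oxygen to migrate: the migrating oxygen is leaving group and nucleophile at once, so substituent effects on it largely cancel, whereas the oxygen that stays must stabilise the developing oxocarbenium carbon, and dibenzofuran O-2 (ortho-OMe and para-furan oxygen) is a much better donor than bay-region O-1 (only meta oxygens), so O-2 should stay on C2 and O-1 should shift to C3, which is the connectivity of the target. C3 is the only possible terminus because the other neighbour of the spiro carbon is the carbonyl carbon, and the oxidant is used up at low temperature before the acid is added so that the new para-methoxyphenol 13 is not oxidised further.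

**Step 9**
Reactants: 13 hexa-O-methyl benzofuro-fused dibenzo[b,e][1,4]dioxin phenol; 14 1-iodo-3,5-dimethoxybenzene
Product: 15 hepta-O-methyl ether of the target
Conditions: CuI (10 mol%), picolinic acid (20 mol%), K3PO4, DMSO, 90 °C, Ar
Reagents that add atoms: none
Why: The Cu-catalysed Ullmann diaryl ether synthesis with picolinic acid as ligand is suited to ortho,ortho-disubstituted phenols and aryl iodides.

**Step 10**
Reactants: 15 hepta-O-methyl ether of the target
Product: 16 target heptaphenol (CNP0256302.0)
Conditions: BBr3 (excess), CH2Cl2, −78 °C → rt; MeOH then H2O quench, work-up under Ar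
Reagents that add atoms: none
Why: Lewis-acid ether cleavage with BBr3 should remove all seven methyl groups, while the aryl–O–aryl bonds of the diaryl ether, dioxin and furan are not cleaved.

**Compound list**

1 | 4-(benzyloxy)-3-methoxyphenol | COc1cc(O)ccc1OCc1ccccc1 | starting material
2 | 4-(benzyloxy)-2-bromo-5-methoxyphenol | COc1cc(O)c(Br)cc1OCc1ccccc1 | intermediate
3 | (3,5-dimethoxyphenyl)boronic acid | COc1cc(OC)cc(B(O)O)c1 | starting material
4 | 1-(benzyloxy)-5-bromo-4-(3,5-dimethoxyphenoxy)-2-methoxybenzene | COc1cc(Oc2cc(OC)cc(OC)c2)c(Br)cc1OCc1ccccc1 | intermediate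
5 | 2-(benzyloxy)-3,7,9-trimethoxydibenzo[b,d]furan | COc1cc(OC)c2c(c1)oc1cc(OC)c(OCc3ccccc3)cc12 | intermediate
6 | 3,7,9-trimethoxydibenzo[b,d]furan-2-ol | COc1cc(OC)c2c(c1)oc1cc(OC)c(O)cc12 | intermediate
7 | 2-hydroxy-3,7,9-trimethoxydibenzo[b,d]furan-1-carbaldehyde | COc1cc(OC)c2c(c1)oc1cc(OC)c(O)c(C=O)c12 | intermediate
8 | 2-fluoro-4,6-dimethoxybenzaldehyde | COc1cc(F)c(C=O)c(OC)c1 | starting material
9 | 2-(2-formyl-3,5-dimethoxyphenoxy)-3,7,9-trimethoxydibenzo[b,d]furan-1-carbaldehyde | COc1cc(OC)c(C=O)c(Oc2c(OC)cc3oc4cc(OC)cc(OC)c4c3c2C=O)c1 | intermediate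
10 | 2-[2-(formyloxy)-3,5-dimethoxyphenoxy]-3,7,9-trimethoxydibenzo[b,d]furan-1-yl formate (bis-formate, not isolated) | COc1cc(OC)c(OC=O)c(Oc2c(OC)cc3oc4cc(OC)cc(OC)c4c3c2OC=O)c1 | intermediate
11 | 2-(2-hydroxy-3,5-dimethoxyphenoxy)-3,7,9-trimethoxydibenzo[b,d]furan-1-ol | COc1cc(OC)c(O)c(Oc2c(OC)cc3oc4cc(OC)cc(OC)c4c3c2O)c1 | intermediate
12 | spiroketal dienone: 2,4-dimethoxycyclohexa-2,4-dien-1-one whose C6 is the ketal carbon of a 1,3-dioxole fused to C1–C2 of 3,7,9-trimethoxydibenzofuran (not isolated) | COC1=CC(OC)=CC2(Oc3c(OC)cc4oc5cc(OC)cc(OC)c5c4c3O2)C1=O | intermediate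
13 | hexa-O-methyl benzofuro-fused dibenzo[b,e][1,4]dioxin phenol (free OH on ring B between its OMe carbon and the dioxin carbon) | COc1cc(OC)c2c(c1O)Oc1c(OC)cc3oc4cc(OC)cc(OC)c4c3c1O2 | intermediate
14 | 1-iodo-3,5-dimethoxybenzene | COc1cc(I)cc(OC)c1 | starting material
15 | hepta-O-methyl ether of the target | COc1cc(OC)cc(Oc2c(OC)cc(OC)c3c2Oc2c(OC)cc4oc5cc(OC)cc(OC)c5c4c2O3)c1 | intermediate
16 | target heptaphenol (CNP0256302.0) | Oc1cc(O)cc(Oc2c(O)cc(O)c3c2Oc2c(O)cc4oc5cc(O)cc(O)c5c4c2O3)c1 | target

**Step count**

Total step count: 10. Longest linear sequence: 10 steps (1 → 16).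

**Steps most likely to fail**

Step 8 (Proposed new method). What may go wrong: oxidation of the dibenzofuranol ring instead of ring B, migration of the other ketal oxygen (which would give the regioisomeric dioxin), or further oxidation of the product phenol. The fallback closes the dioxin by two known C–O bond formations without any ring-size change; it sets out from 8 (together with 7) and comes back to the route at 13. Bromination of 8 with NBS in MeCN should occur at C3 (ortho to one OMe, para to the other) and give 3-bromo-2-fluoro-4,6-dimethoxybenzaldehyde F1. SNAr with 7 (K2CO3, DMF) should displace only the fluoride ortho to CHO and give 2-(6-bromo-2-formyl-3,5-dimethoxyphenoxy)-3,7,9-trimethoxydibenzo[b,d]furan-1-carbaldehyde F2. Oxidation with mCPBA followed by K2CO3/MeOH should give, through the bromo bis-formate F3, 2-(6-bromo-2-hydroxy-3,5-dimethoxyphenoxy)-3,7,9-trimethoxydibenzo[b,d]furan-1-ol F4. Intramolecular Ullmann etherification (CuI, N,N-dimethylglycine, Cs2CO3, dioxane, 100 °C) between the dibenzofuran 1-OH and the C–Br bond should then give 13.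

Step 6. What may go wrong: low conversion, because the phenoxide of 7 is hindered on both sides and deactivated by the ortho-formyl group, together with thermal degradation of the two aldehydes. The fallback makes the nucleophile a catecholate; it sets out from 7 and comes back at 11. Dakin oxidation of 7 (H2O2, aq. NaOH/THF, 0 °C) should give 3,7,9-trimethoxydibenzo[b,d]furan-1,2-diol F5. Mono-SNAr with 8 (1 equiv K2CO3, DMF, 80 °C, Ar) is expected at the less hindered O-2 and should give 2-[(1-hydroxy-3,7,9-trimethoxydibenzo[b,d]furan-2-yl)oxy]-4,6-dimethoxybenzaldehyde F6. Baeyer–Villiger oxidation (mCPBA, then K2CO3/MeOH) should give 11 through the aryl formate F7. The site selectivity of the mono-arylation is not critical, because both catechol oxygens end on the same spiro carbon in step 8.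

Step 9. What may go wrong: slow coupling of a phenoxide flanked by two oxygen substituents, and oxidative degradation of this para-methoxyphenoxide under basic copper conditions. The fallback is a metal-free arylation at iodine(III); it sets out from 13 (with 14 as source of the aryl group) and comes back at 15. Treatment of 14 with mCPBA and TsOH·H2O, then 1,3,5-trimethoxybenzene, should give (3,5-dimethoxyphenyl)(2,4,6-trimethoxyphenyl)iodonium tosylate F8. Reaction of 13 with F8 (K2CO3, MeCN, rt to 40 °C) should transfer the 3,5-dimethoxyphenyl group to oxygen by ligand coupling, with the trimethoxyphenyl group staying on iodine, and give 15.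

**Further compounds**

F1 | step 8 | 3-bromo-2-fluoro-4,6-dimethoxybenzaldehyde | COc1cc(OC)c(C=O)c(F)c1Br
F2 | step 8 | 2-(6-bromo-2-formyl-3,5-dimethoxyphenoxy)-3,7,9-trimethoxydibenzo[b,d]furan-1-carbaldehyde | COc1cc(OC)c(C=O)c(Oc2c(OC)cc3oc4cc(OC)cc(OC)c4c3c2C=O)c1Br
F3 | step 8 | 2-[6-bromo-2-(formyloxy)-3,5-dimethoxyphenoxy]-3,7,9-trimethoxydibenzo[b,d]furan-1-yl formate | COc1cc(OC)c(OC=O)c(Oc2c(OC)cc3oc4cc(OC)cc(OC)c4c3c2OC=O)c1Br
F4 | step 8 | 2-(6-bromo-2-hydroxy-3,5-dimethoxyphenoxy)-3,7,9-trimethoxydibenzo[b,d]furan-1-ol | COc1cc(OC)c(O)c(Oc2c(OC)cc3oc4cc(OC)cc(OC)c4c3c2O)c1Br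
F5 | step 6 | 3,7,9-trimethoxydibenzo[b,d]furan-1,2-diol | COc1cc(OC)c2c(c1)oc1cc(OC)c(O)c(O)c12
F6 | step 6 | 2-[(1-hydroxy-3,7,9-trimethoxydibenzo[b,d]furan-2-yl)oxy]-4,6-dimethoxybenzaldehyde | COc1cc(OC)c(C=O)c(Oc2c(OC)cc3oc4cc(OC)cc(OC)c4c3c2O)c1
F7 | step 6 | 2-[(1-hydroxy-3,7,9-trimethoxydibenzo[b,d]furan-2-yl)oxy]-4,6-dimethoxyphenyl formate | COc1cc(OC)c(OC=O)c(Oc2c(OC)cc3oc4cc(OC)cc(OC)c4c3c2O)c1
F8 | step 9 | (3,5-dimethoxyphenyl)(2,4,6-trimethoxyphenyl)iodonium tosylate | COc1cc(OC)cc([I+]c2c(OC)cc(OC)cc2OC)c1.Cc1ccc(S(=O)(=O)[O-])cc1
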